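If I followed the fraction of protic impurity left rather than the target made, I needed one number per temperature.

| flask | starting material | other conformer | protic impurity | temperature | remark | time |
|---|---|---|---|---|---|---|
| south-west | 0.035 M | 1 equiv | 0.049 M | 75 °C | run made earlier |  |
| north | 0.035 M | 1 equiv | 0.077 M | 86 °C | run made earlier |  |
| west | 0.070 M | 1 equiv | 0.035 M | 75 °C | run made earlier |  |
| winter | 0.035 M | 1.00 equiv | 0.0350 M | 90 °C |  | 3.0 d |
| spring | 0.035 M | 1.00 equiv | 0.0350 M | 70 °C |  | 3.0 d |

- south-west (time / d: target / %, starting material / %): 0.417: 6.9, 11.5; 1.04: 8.5, 1.7; 2.00: 9.5, 0; 4.00: 8.9, 0; 6.00: 8.4, 0.5; 8.00: 9.8, 0.5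
- north (time / d: target / %, starting material / %): 0.500: 9.6, 0; 1.04: 10.2, 0.9; 1.67: 9.7, 0; 2.08: 8.6, 0.1; 2.50: 10.0, 0.3; 3.00: 10.0, 0; 4.00: 9.8, 0.2
- west (time / d: target / %, starting material / %): 1.25: 12.0, 3.5; 2.50: 12.9, 1.0; 4.00: 13.4, 0; 6.00: 12.3, 0; 8.00: 12.6, 0

(standard deviation of a reading: 0.5 percentage points)

- steps thought possible: starting material + protic impurity -> quenched substrate; other conformer -> isomer of the product; third conformer -> third product; starting material -> target; other conformer <-> third conformer; starting material <-> other conformer
- in a conversion other conformer counts as not yet reacted; third conformer counts as reacted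

* the flask that comes out highest in amount of target, in percent of the starting material and other conformer together charged, or "all alike" when all lie within 1.5 percentage points (winter / spring / all alike)
* target at the end, in percent of the starting material and other conformer together charged, winter
* target at the end, in percent of the starting material and other conformer together charged, spring

I took the rate of target over the rate of quenching to vary as one over the impurity present. Each equal fractional bite of impurity then brings the same target: p = ρ ln(1/f), with p the target and f the impurity left, both as fractions. I call ρ the impurity mark, a selectivity factor for a fixed temperature and charge, and I counted impurity as a fraction of the charge too.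

I assumed that the other conformer's half gave no target, so the starting material's half split between target, quenching and a leak of λ times p. West averaged 12.8% target. Taking its impurity as used up gave λ = 0.953. But that assumption makes λ a lower limit, so I rounded it up to 1 for the rest of the reckoning, and this doubt stayed in my answers.

South-west, averaging 9.15%, then read ρ = 0.152. North, averaging 9.70%, read 0.298. North was still cooler than winter, so I carried the same rise per degree onward. That gave the impurity mark for winter, 0.380, and 0.112 for spring.

In both flasks the balance reduces to p = u f, with u = 0.250. Meeting the rule, this gave 16.3% for winter and 9.99% for spring.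

Was spring finished? The readings of south-west, which was warmer than spring, gave starting material a half-life of 0.226 d, and 3.0 d is far longer than that, so I estimated that spring's target was nearly complete. My figure for winter stood above my figure for spring by 6.3 percentage points, more than the margin.

The forecast differed from my figures: winter, with 14.5% for winter and 9.6% for spring, and it held that “higher temperature favours target”.

The flasks gave winter, with 15.7% for winter and 9.88% for spring.

    starting material + protic impurity → quenched substrate (k = 0.0990 M⁻¹ min⁻¹, Ea = 71.0 kJ mol⁻¹)
    other conformer → isomer of the product (k = 0.00700 min⁻¹, Ea = 124 kJ mol⁻¹)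
    third conformer → third product (k = 0.00170 min⁻¹, Ea = 107 kJ mol⁻¹)
    starting material → target (k = 0.00220 min⁻¹, Ea = 113 kJ mol⁻¹)
    other conformer ⇌ third conformer (K = 1.20, k = 0.00840 min⁻¹, Ea = 106 kJ mol⁻¹, ΔH = 5.00 kJ mol⁻¹)
    starting material ⇌ other conformer (K = 1.80, k = 0.00490 min⁻¹, Ea = 122 kJ mol⁻¹, ΔH = −72.0 kJ mol⁻¹)
    (constants at 90 °C)

Winter kept 61% of its impurity, so my mark predicted 18.9% target, more than it made. Read back from the flask, the mark was 0.317, lower than mine. The neighbouring flask, like winter but charged with 0.0088 M of impurity, kept 52% of it. The read-back mark gave it 20.8%, and the flask held 20.8% target.

The runs were generated by integration with made-up constants.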